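**Retrosynthetic overview**
1. Target 30 ⇐ 11,13-epoxide 28 (chloride opens at C13) ⇐ α-methylene lactone 27 (nucleophilic epoxidation).
2. 27 ⇐ open-chain hydroxy aldehyde 25: the SmI2 ketyl of the C6 aldehyde adds to C7 of a 2-(acetoxymethyl)enoate; acetate loss and lactonisation then give the ten-membered carbocycle and the γ-lactone in one step (C6–C7).
3. 25 ⇐ C8 aldehyde 14 + bromoacrylate 18 (C7–C8, Nozaki–Hiyama–Kishi) + tiglic acid 21; 14 ⇐ furanone 10 + (S)-glyceraldehyde acetonide 11 (C9–C10 aldol, the dioxolane carbon becomes the C8 aldehyde).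
4. 10 ⇐ alkynol 5 + lactic Weinreb amide 7 (C1–C2, hydroxy ynone → 3(2H)-furanone); 5 ⇐ mesylate 2 + aldehyde 3 (C4–C5, anti propargylation).
5. Ring order: furanone first (step 4), then carbocycle and lactone together (step 12).

Numbering (germacrane locants of the target): C1 ketone, C2=C3 enol ether, C4 (methyl C15), C5 carbinol, C6 lactone carbinol, C7, C8 (tiglate), C9 carbinol, C10 (methyl C14, ring oxygen to C3), C11, C12 lactone carbonyl, C13 CH2Cl. The target is 4R,5S,6S,7S,8S,9S,10S,11S.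

Assumption: 3 is dehydrated before use and 11 is bought (otherwise two steps from L-ascorbic acid).

Step 1
Reactants: 1 (R)-but-3-yn-2-ol
Product: 2 (R)-but-3-yn-2-yl methanesulfonate
Conditions: MsCl, Et3N, CH2Cl2, −78 to 0 °C
Reagents that add atoms: methanesulfonyl chloride, CS(=O)(=O)Cl
Why: O-sulfonylation of the secondary alcohol, with the stereocentre untouched (retention).

Step 2
Reactants: 2 (R)-but-3-yn-2-yl methanesulfonate; 3 2,2-dimethoxyacetaldehyde
Product: 5 (2S,3S)-1,1-dimethoxy-3-methylpent-4-yn-2-ol, via allenylzinc reagent 4 (not isolated)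
Conditions: Pd(OAc)2 (5 mol%), PPh3 (5 mol%), Et2Zn (3 equiv), THF, −78 to −20 °C
Reagents that add atoms: none
Why: Marshall–Tamaru propargylation, in which zerovalent palladium displaces the mesylate anti (SN2'), Et2Zn transmetalates to allenylzinc 4 and this adds through a cyclic SE2' chair, so that net inversion at the methyl carbon sets C4 and the chair sets the C5 hydroxyl anti to the methyl.

Step 3
Reactants: 6 ethyl (S)-lactate
Product: 7 (S)-2-hydroxy-N-methoxy-N-methylpropanamide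
Conditions: MeNHOMe·HCl, i-PrMgCl (3 equiv), THF, −20 to 0 °C
Reagents that add atoms: N,O-dimethylhydroxylamine hydrochloride, CNOC.Cl
Why: Weinreb amide formation by aminolysis of the ester with the magnesium amide; the lactate centre becomes the enolisable C10 of 10 and is erased in step 5.

Step 4
Reactants: 5 (2S,3S)-1,1-dimethoxy-3-methylpent-4-yn-2-ol; 7 (S)-2-hydroxy-N-methoxy-N-methylpropanamide
Product: 10 5-[(2R,3S)-3-hydroxy-4,4-dimethoxybutan-2-yl]-2-methylfuran-3(2H)-one (C2 epimers), via hydroxy ynone 8 (not isolated), via diethylamino enone 9 (not isolated)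
Conditions: 5, n-BuLi (2.1 equiv), THF, −78 °C; lithium alkoxide of 7 (7 + n-BuLi, 1.3 equiv), −78 to 0 °C; then EtOH, Et2NH, 23 °C; then AcOH–H2O
Reagents that add atoms: none
Why: Acetylide acylation by the Weinreb amide gives ynone 8, amine conjugate addition gives enaminone 9, and the α'-hydroxyl displaces the amine by addition–elimination to close the 3(2H)-furanone, with C4 and C5 untouched.

Step 5
Reactants: 10 5-[(2R,3S)-3-hydroxy-4,4-dimethoxybutan-2-yl]-2-methylfuran-3(2H)-one; 11 (S)-2,2-dimethyl-1,3-dioxolane-4-carbaldehyde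
Product: 13 bis-TBS aldol adduct (C5-OTBS; C9-OTBS; 4R,5S,9S,10S; dioxolane 4S), via aldol diol 12 (not isolated)
Conditions: LiN(iPr)2 (2.2 equiv), THF, −78 °C; 11; then TBSOTf (2.6 equiv), −78 to −40 °C
Reagents that add atoms: tert-butyldimethylsilyl trifluoromethanesulfonate, CC(C)(C)[Si](C)(C)OS(=O)(=O)C(F)(F)F
Why: Lithium aldol of the furan-3-olate at C10, where the Zimmerman–Traxler chair (methyl cis to O–Li) places the C14 methyl syn and the ring oxygen anti to the new C9 hydroxyl and Felkin–Anh attack anti to the dioxolane oxygen of the (S)-aldehyde fixes the absolute sense of C9 and C10; both alkoxides are silylated in the flask.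

Step 6
Reactants: 13 bis-TBS aldol adduct
Product: 14 C8 aldehyde (2R)-2-[(tert-butyldimethylsilyl)oxy]-2-[(2S)-furanonyl]acetaldehyde (C5-OTBS and C6 acetal retained)
Conditions: H5IO6, EtOAc, 0 to 23 °C
Reagents that add atoms: none
Why: One-pot hydrolysis and glycol cleavage of the terminal acetonide turns the auxiliary stereocentre into the C8 aldehyde, while the C9 silyl ether blocks over-cleavage and retro-aldol and the α-silyloxy acetal is too deactivated to hydrolyse.

Step 7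
Reactants: 15 methyl 2-(bromomethyl)acrylate
Product: 17 methyl (Z)-3-bromo-2-(bromomethyl)acrylate, via tribromide 16 (not isolated)
Conditions: Br2, CH2Cl2, 0 °C; then Et3N, 0 to 23 °C
Reagents that add atoms: bromine, BrBr
Why: Bromine addition gives the symmetric tribromide, whose anti E2 dehydrobromination has only one constitutional outcome and places the vinyl bromine trans to the ester, as in the bromination–dehydrobromination of methacrylates.

Step 8
Reactants: 17 methyl (Z)-3-bromo-2-(bromomethyl)acrylate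
Product: 18 methyl (E)-2-(acetoxymethyl)-3-bromoacrylate
Conditions: KOAc, DMF, 0 to 23 °C
Reagents that add atoms: potassium acetate, CC(=O)[O-].[K+]
Why: SN2 displacement of the primary allylic bromide by acetate, leaving the alkene geometry unchanged (only the CIP descriptor changes).

Step 9
Reactants: 14 C8 aldehyde; 18 methyl (E)-2-(acetoxymethyl)-3-bromoacrylate
Product: 20 allylic alcohol methyl (2E,4S,5S)-2-(acetoxymethyl)-5-silyloxy-5-furanonyl-4-hydroxypent-2-enoate, via alkenylchromium dichloride 19 (not isolated)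
Conditions: CrCl2 (6 equiv), NiCl2 (2 mol%), DMSO, 23 °C
Reagents that add atoms: none
Why: Nozaki–Hiyama–Kishi coupling (zerovalent nickel inserts with retention, transmetalation to trivalent chromium) in which Felkin–Anh addition anti to the C9 silyloxy group sets C8 and the E enoate geometry (carbinol trans to the ester) prevents lactonisation.

Step 10
Reactants: 20 allylic alcohol; 21 tiglic acid
Product: 23 C8 tiglate, via mixed anhydride 22 (not isolated)
Conditions: 21, 2,4,6-trichlorobenzoyl chloride, Et3N, THF, 23 °C; then 20, DMAP, toluene, 23 °C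
Reagents that add atoms: none
Why: Yamaguchi esterification acylates the only free hydroxyl (C8) without touching stereocentres and without the ketene pathway that scrambles tigloyl chloride.

Step 11
Reactants: 23 C8 tiglate
Product: 25 hydroxy aldehyde (C5-OH; C6 aldehyde; C9-OTBS), via hydroxy acetal 24 (not isolated)
Conditions: HF·pyridine, pyridine, THF, 0 °C; then 2 M aq. HCl to pH 1, THF, 23 °C
Reagents that add atoms: water, O
Why: Sterically governed desilylation removes the C5 silyl ether while the C9 one (next to quaternary C10) stays, and dilute aqueous acid then hydrolyses the dimethyl acetal; no stereocentre is involved and 25 is used crude.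

Step 12
Reactants: 25 hydroxy aldehyde
Product: 27 α-methylene lactone (4R,5S,6S,7S,8S,9S,10S)-9-silyloxy-5-hydroxy-1-oxo-3,10-epoxygermacra-2,11(13)-dien-12,6-olid-8-yl tiglate, via carbocyclic hydroxy ester 26 (not isolated)
Conditions: SmI2 (2.5 equiv), THF, 2 mM (syringe-pump addition of 25), −78 to −20 °C
Reagents that add atoms: none
Why: Proposed new method: SmI2 turns the aldehyde into a trivalent-samarium ketyl (nucleophilic C6) that adds to the enoate β-carbon C7, a second electron gives the samarium enolate which expels acetate to the exo-methylene ester 26 and the C6 alkoxide lactonises; C6 is set syn to C5 by the five-membered samarium chelate with the free C5 hydroxyl (attack anti to C4) and C7 by A(1,3) strain in the enoate (C8–H in the alkene plane, attack anti to the C9 branch), together giving the trans-fused lactone; the closest known reactions are SmI2 ketyl–acrylate coupling to γ-lactones, SmI2 ketyl–olefin medium-ring closures and β-acyloxy elimination from samarium enolates.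

Step 13
Reactants: 27 α-methylene lactone
Product: 28 11,13-epoxide (11R)
Conditions: t-BuOOH (decane), DBU, CH2Cl2, 0 °C
Reagents that add atoms: tert-butyl hydroperoxide, CC(C)(C)OO
Why: Weitz–Scheffer nucleophilic epoxidation selects the exo-methylene lactone over the tiglate and the vinylogous ester, and the enolate closes on oxygen from the face opposite the C8 substituent (cis to H7), setting C11.

Step 14
Reactants: 28 11,13-epoxide
Product: 30 target (4R,5S,6S,7S,8S,9S,10S,11S)-13-chloro-5,9,11-trihydroxy-1-oxo-3,10-epoxygermacr-2-en-12,6-olid-8-yl (E)-2-methylbut-2-enoate, via chlorohydrin silyl ether 29 (not isolated)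
Conditions: HCl (4 M in dioxane), CH2Cl2, 0 °C; then MeOH, 23 °C
Reagents that add atoms: hydrogen chloride, Cl
Why: Chloride opens the glycidic epoxide by SN2 at the primary C13 with the C11–O bond retained, and acidic methanol then removes the C9 silyl ether.

**Compound list**
1 | (R)-but-3-yn-2-ol | C[C@@H](O)C#C | starting material
2 | (R)-but-3-yn-2-yl methanesulfonate | C[C@@H](OS(C)(=O)=O)C#C | intermediate
3 | 2,2-dimethoxyacetaldehyde | COC(OC)C=O | starting material
4 | ethyl[(P)-buta-1,2-dien-1-yl]zinc | CC[Zn]C=[C@@]=CC | intermediate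
5 | (2S,3S)-1,1-dimethoxy-3-methylpent-4-yn-2-ol | COC(OC)[C@@H](O)[C@@H](C)C#C | intermediate
6 | ethyl (S)-lactate | C[C@H](O)C(=O)OCC | starting material
7 | (S)-2-hydroxy-N-methoxy-N-methylpropanamide | C[C@H](O)C(=O)N(C)OC | intermediate
8 | (2S,6S,7S)-2,7-dihydroxy-8,8-dimethoxy-6-methyloct-4-yn-3-one | COC(OC)[C@@H](O)[C@@H](C)C#CC(=O)[C@H](C)O | intermediate
9 | (2S,4E,6S,7S)-5-(diethylamino)-2,7-dihydroxy-8,8-dimethoxy-6-methyloct-4-en-3-one | COC(OC)[C@@H](O)[C@@H](C)/C(N(CC)CC)=C\C(=O)[C@H](C)O | intermediate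
10 | 5-[(2R,3S)-3-hydroxy-4,4-dimethoxybutan-2-yl]-2-methylfuran-3(2H)-one (ring C2 = C10, epimer mixture) | COC(OC)[C@@H](O)[C@@H](C)C1=CC(=O)C(C)O1 | intermediate
11 | (S)-2,2-dimethyl-1,3-dioxolane-4-carbaldehyde | CC1(C)OC[C@@H](C=O)O1 | starting material
12 | (2S)-2-[(S)-[(4S)-2,2-dimethyl-1,3-dioxolan-4-yl](hydroxy)methyl]-5-[(2R,3S)-3-hydroxy-4,4-dimethoxybutan-2-yl]-2-methylfuran-3(2H)-one (formed as its dilithium alkoxide) | COC(OC)[C@@H](O)[C@@H](C)C1=CC(=O)[C@@](C)(O1)[C@@H](O)[C@@H]2COC(C)(C)O2 | intermediate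
13 | (2S)-2-[(S)-[(tert-butyldimethylsilyl)oxy][(4S)-2,2-dimethyl-1,3-dioxolan-4-yl]methyl]-5-[(2R,3S)-3-[(tert-butyldimethylsilyl)oxy]-4,4-dimethoxybutan-2-yl]-2-methylfuran-3(2H)-one | COC(OC)[C@@H](O[Si](C)(C)C(C)(C)C)[C@@H](C)C1=CC(=O)[C@@](C)(O1)[C@@H](O[Si](C)(C)C(C)(C)C)[C@@H]2COC(C)(C)O2 | intermediate
14 | (2R)-2-[(tert-butyldimethylsilyl)oxy]-2-[(2S)-5-[(2R,3S)-3-[(tert-butyldimethylsilyl)oxy]-4,4-dimethoxybutan-2-yl]-2-methyl-3-oxo-2,3-dihydrofuran-2-yl]acetaldehyde | COC(OC)[C@@H](O[Si](C)(C)C(C)(C)C)[C@@H](C)C1=CC(=O)[C@@](C)(O1)[C@@H](O[Si](C)(C)C(C)(C)C)C=O | intermediate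
15 | methyl 2-(bromomethyl)acrylate | C=C(CBr)C(=O)OC | starting material
16 | methyl 2,3-dibromo-2-(bromomethyl)propanoate | COC(=O)C(Br)(CBr)CBr | intermediate
17 | methyl (Z)-3-bromo-2-(bromomethyl)acrylate | Br/C=C(\CBr)C(=O)OC | intermediate
18 | methyl (E)-2-(acetoxymethyl)-3-bromoacrylate | Br/C=C(\COC(C)=O)C(=O)OC | intermediate
19 | [(E)-2-(acetoxymethyl)-3-methoxy-3-oxoprop-1-en-1-yl]chromium dichloride | Cl[Cr](Cl)/C=C(\COC(C)=O)C(=O)OC | intermediate
20 | methyl (2E,4S,5S)-2-(acetoxymethyl)-5-[(tert-butyldimethylsilyl)oxy]-5-[(2S)-5-[(2R,3S)-3-[(tert-butyldimethylsilyl)oxy]-4,4-dimethoxybutan-2-yl]-2-methyl-3-oxo-2,3-dihydrofuran-2-yl]-4-hydroxypent-2-enoate | COC(OC)[C@@H](O[Si](C)(C)C(C)(C)C)[C@@H](C)C1=CC(=O)[C@@](C)(O1)[C@@H](O[Si](C)(C)C(C)(C)C)[C@@H](O)/C=C(\COC(C)=O)C(=O)OC | intermediate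
21 | tiglic acid, (E)-2-methylbut-2-enoic acid | C/C=C(\C)C(=O)O | starting material
22 | (E)-2-methylbut-2-enoic 2,4,6-trichlorobenzoic anhydride | C/C=C(\C)C(=O)OC(=O)c1c(Cl)cc(Cl)cc1Cl | intermediate
23 | methyl (2E,4S,5S)-2-(acetoxymethyl)-5-[(tert-butyldimethylsilyl)oxy]-5-[(2S)-5-[(2R,3S)-3-[(tert-butyldimethylsilyl)oxy]-4,4-dimethoxybutan-2-yl]-2-methyl-3-oxo-2,3-dihydrofuran-2-yl]-4-{[(2E)-2-methylbut-2-enoyl]oxy}pent-2-enoate | COC(OC)[C@@H](O[Si](C)(C)C(C)(C)C)[C@@H](C)C1=CC(=O)[C@@](C)(O1)[C@@H](O[Si](C)(C)C(C)(C)C)[C@@H](OC(=O)/C(C)=C/C)/C=C(\COC(C)=O)C(=O)OC | intermediate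
24 | methyl (2E,4S,5S)-2-(acetoxymethyl)-5-[(tert-butyldimethylsilyl)oxy]-5-[(2S)-5-[(2R,3S)-3-hydroxy-4,4-dimethoxybutan-2-yl]-2-methyl-3-oxo-2,3-dihydrofuran-2-yl]-4-{[(2E)-2-methylbut-2-enoyl]oxy}pent-2-enoate | COC(OC)[C@@H](O)[C@@H](C)C1=CC(=O)[C@@](C)(O1)[C@@H](O[Si](C)(C)C(C)(C)C)[C@@H](OC(=O)/C(C)=C/C)/C=C(\COC(C)=O)C(=O)OC | intermediate
25 | methyl (2E,4S,5S)-2-(acetoxymethyl)-5-[(tert-butyldimethylsilyl)oxy]-5-[(2S)-5-[(2R,3S)-3-hydroxy-4-oxobutan-2-yl]-2-methyl-3-oxo-2,3-dihydrofuran-2-yl]-4-{[(2E)-2-methylbut-2-enoyl]oxy}pent-2-enoate | O=C[C@@H](O)[C@@H](C)C1=CC(=O)[C@@](C)(O1)[C@@H](O[Si](C)(C)C(C)(C)C)[C@@H](OC(=O)/C(C)=C/C)/C=C(\COC(C)=O)C(=O)OC | intermediate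
26 | methyl (4R,5S,6S,7S,8S,9S,10S)-9-[(tert-butyldimethylsilyl)oxy]-5,6-dihydroxy-8-{[(E)-2-methylbut-2-enoyl]oxy}-1-oxo-3,10-epoxygermacra-2,11(13)-dien-12-oate (formed as its samarium alkoxide) | C/C=C(\C)C(=O)O[C@H]1[C@@H](C(=C)C(=O)OC)[C@H](O)[C@@H](O)[C@@H](C)C2=CC(=O)[C@@](C)(O2)[C@H]1O[Si](C)(C)C(C)(C)C | intermediate
27 | (4R,5S,6S,7S,8S,9S,10S)-9-[(tert-butyldimethylsilyl)oxy]-5-hydroxy-1-oxo-3,10-epoxygermacra-2,11(13)-dien-12,6-olid-8-yl (E)-2-methylbut-2-enoate | C/C=C(\C)C(=O)O[C@H]1[C@@H]2[C@H](OC(=O)C2=C)[C@@H](O)[C@@H](C)C2=CC(=O)[C@@](C)(O2)[C@H]1O[Si](C)(C)C(C)(C)C | intermediate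
28 | (4R,5S,6S,7S,8S,9S,10S,11R)-9-[(tert-butyldimethylsilyl)oxy]-11,13-epoxy-5-hydroxy-1-oxo-3,10-epoxygermacr-2-en-12,6-olid-8-yl (E)-2-methylbut-2-enoate | C/C=C(\C)C(=O)O[C@H]1[C@@H]2[C@H](OC(=O)[C@]2(O3)C3)[C@@H](O)[C@@H](C)C2=CC(=O)[C@@](C)(O2)[C@H]1O[Si](C)(C)C(C)(C)C | intermediate
29 | (4R,5S,6S,7S,8S,9S,10S,11S)-9-[(tert-butyldimethylsilyl)oxy]-13-chloro-5,11-dihydroxy-1-oxo-3,10-epoxygermacr-2-en-12,6-olid-8-yl (E)-2-methylbut-2-enoate | C/C=C(\C)C(=O)O[C@H]1[C@@H]2[C@H](OC(=O)[C@]2(O)CCl)[C@@H](O)[C@@H](C)C2=CC(=O)[C@@](C)(O2)[C@H]1O[Si](C)(C)C(C)(C)C | intermediate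
30 | (4R,5S,6S,7S,8S,9S,10S,11S)-13-chloro-5,9,11-trihydroxy-1-oxo-3,10-epoxygermacr-2-en-12,6-olid-8-yl (E)-2-methylbut-2-enoate (CNP0340393.1) | C/C=C(\C)C(=O)O[C@H]1[C@@H]2[C@H](OC(=O)[C@]2(O)CCl)[C@@H](O)[C@@H](C)C2=CC(=O)[C@@](C)(O2)[C@H]1O | target

**Totals**
Total step count: 14. Longest linear sequence: 11 steps (1, 2, 4, 5, 6, 9, 10, 11, 12, 13, 14) from 1. Steps 3, 7 and 8 prepare the side reagents 7 and 18.

**Three steps most likely to fail**

Step 12 (ketyl macrocyclisation). Pinacol dimerisation, simple reduction, loss of the C5 oxygen or the wrong C6/C7 pairing are all possible.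

Step 5 (aldol at the quaternary C10). The closed lithium transition state may give poor selectivity at C9/C10, or the dianion may fragment. The fallback sets out from 10 and uses an open, Lewis-acid-mediated aldol of an isolated nucleophile. TBSOTf and Et3N give the 3-silyloxyfuran F1 (C5 silylated at the same time). BF3·OEt2-promoted Mukaiyama aldol with 11 at −78 °C gives the C9-hydroxy aldol F2. TBSOTf with 2,6-lutidine then silylates C9, and the route is rejoined at 13.

Step 13 (nucleophilic epoxidation). The free C5 hydroxyl may add to the exo-methylene group under base, or face selectivity may be poor. The fallback sets out from 27 and avoids basic peroxide. OsO4 (catalytic) with N-methylmorpholine N-oxide dihydroxylates the exo-methylene from the face opposite C8 to give the 11,13-diol F3. Appel chlorination (PPh3, CCl4) of the primary hydroxyl then rejoins the route at 29, which acidic methanol converts to 30 as in the second half of step 14.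

**Further compounds**
F1 | step 5 | tert-butyl{[5-[(2R,3S)-3-[(tert-butyldimethylsilyl)oxy]-4,4-dimethoxybutan-2-yl]-2-methylfuran-3-yl]oxy}dimethylsilane | COC(OC)[C@@H](O[Si](C)(C)C(C)(C)C)[C@@H](C)c1cc(O[Si](C)(C)C(C)(C)C)c(C)o1
F2 | step 5 | (2S)-2-[(S)-[(4S)-2,2-dimethyl-1,3-dioxolan-4-yl](hydroxy)methyl]-5-[(2R,3S)-3-[(tert-butyldimethylsilyl)oxy]-4,4-dimethoxybutan-2-yl]-2-methylfuran-3(2H)-one | COC(OC)[C@@H](O[Si](C)(C)C(C)(C)C)[C@@H](C)C1=CC(=O)[C@@](C)(O1)[C@@H](O)[C@@H]2COC(C)(C)O2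
F3 | step 13 | (4R,5S,6S,7S,8S,9S,10S,11R)-9-[(tert-butyldimethylsilyl)oxy]-5,11,13-trihydroxy-1-oxo-3,10-epoxygermacr-2-en-12,6-olid-8-yl (E)-2-methylbut-2-enoate | C/C=C(\C)C(=O)O[C@H]1[C@@H]2[C@H](OC(=O)[C@]2(O)CO)[C@@H](O)[C@@H](C)C2=CC(=O)[C@@](C)(O2)[C@H]1O[Si](C)(C)C(C)(C)C
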